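**Plan**
- Retrosynthetic cuts: C5=C6 (ring-closing metathesis); C8–C17 and the C7–O acyl bond (Reformatsky lactone); C7–C8 (alkoxyallylboration); C2–C3 (organolithium on a lactone); and ring A at C13–C14 together with C1–C10 ([4+2]).
- Enabling feature: ring A (C1, C10–C14) is a cyclohexane with oxygen on C14, and its C10–C1 bond is flanked by C9–O and C2. Tying C9–O to C2 as an ester links a C10=C11–C12=C13 diene to a C1=C14 dienophile, so the cycloaddition is intramolecular and also closes a temporary γ-lactone (C10–C9–O–C2–C1).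
- Forward order: dienyl ester from glyceraldehyde → cycloaddition (ring A plus temporary lactone) → lactone opened by the C3–C5 chain (C2 becomes a ketone, the tether oxygen becomes 9-OH) → 11-OH → C7/C8 → butyrolactone (ring C) → ten-membered ring B.
- Stereochemistry: C9 from (R)-glyceraldehyde acetonide; C10, C1 and C14 relayed from C9 in the cycloaddition; C11 directed by 9-OH; C2 by CBS reduction; C7 by the allylborane; C8 and C17 in the cyclic Reformatsky; the Z alkene by the ring.

Key step: step 7

Remark: atoms carry briarane numbers (C1–C20) and α/β as in the target (H-10 α, CH3-15 β); compound 20 is an inconsequential epimer mixture at its bromine-bearing carbon; the allylborane antipode in step 15 is chosen on the assumption that the (+)-α-pinene-derived reagent gives (R)-pent-4-en-2-ol from acetaldehyde.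

Step 1
Reactants: 1 (R)-2,2-dimethyl-1,3-dioxolane-4-carbaldehyde
Product: 2 (E)-3-[(4S)-2,2-dimethyl-1,3-dioxolan-4-yl]-2-methylprop-2-enal
Conditions: Ph3P=C(CH3)CHO, PhMe, 80 °C
Reagents that add atoms: 2-(triphenylphosphoranylidene)propanal, CC(C=O)=P(c1ccccc1)(c1ccccc1)c1ccccc1
Why: Wittig olefination with a stabilised ylide should give the E enal (C9 trans to C12) without added base, so the chiral-pool C9 centre is not epimerised.

Step 2
Reactants: 2 (E)-3-[(4S)-2,2-dimethyl-1,3-dioxolan-4-yl]-2-methylprop-2-enal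
Product: 3 (4S)-2,2-dimethyl-4-[(1E)-2-methylbuta-1,3-dienyl]-1,3-dioxolane
Conditions: Ph3PCH3Br, KOtBu, THF, 0 °C
Reagents that add atoms: methyltriphenylphosphonium bromide (used as its ylide), C[P+](c1ccccc1)(c1ccccc1)c1ccccc1.[Br-]
Why: Wittig methylenation of the enal should give the C10=C11–C12=C13 diene with the E geometry of C10=C11 untouched.

Step 3
Reactants: 3 (4S)-2,2-dimethyl-4-[(1E)-2-methylbuta-1,3-dienyl]-1,3-dioxolane
Product: 4 (2S,3E)-4-methylhexa-3,5-diene-1,2-diol
Conditions: AcOH/H2O (4:1), 25 °C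
Reagents that add atoms: none
Why: Acid-catalysed acetal hydrolysis; dilute acetic acid is mild enough not to ionise the dienylic C9–O bond.

Step 4
Reactants: 4 (2S,3E)-4-methylhexa-3,5-diene-1,2-diol
Product: 5 (2S,3E)-1-(tert-butyldimethylsilyloxy)-4-methylhexa-3,5-dien-2-ol
Conditions: TBSCl, imidazole, CH2Cl2, −20 °C
Reagents that add atoms: tert-butyldimethylsilyl chloride, CC(C)(C)[Si](C)(C)Cl
Why: Silylation should be selective for the primary C8 hydroxyl on steric grounds, leaving 9-OH free for the tether.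

Step 5
Reactants: 5 (2S,3E)-1-(tert-butyldimethylsilyloxy)-4-methylhexa-3,5-dien-2-ol
Product: 6 (2S,3E)-1-(tert-butyldimethylsilyloxy)-4-methylhexa-3,5-dien-2-yl propanoate
Conditions: (EtCO)2O, Et3N, DMAP (cat.), CH2Cl2, 0 °C
Reagents that add atoms: propanoic anhydride, CCC(=O)OC(=O)CC
Why: DMAP-catalysed acylation of the secondary allylic alcohol installs C2, C1 and C15 as the tether ester.

Step 6
Reactants: 6 (2S,3E)-1-(tert-butyldimethylsilyloxy)-4-methylhexa-3,5-dien-2-yl propanoate
Product: 8 (2S,3E)-1-(tert-butyldimethylsilyloxy)-4-methylhexa-3,5-dien-2-yl (Z)-2-methyl-3-(triisopropylsilyloxy)prop-2-enoate, via lithium formyl-ester enolate 7 (not isolated)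
Conditions: LiN(iPr)2 (2.2 equiv), THF, −78 °C; HCO2CH2CF3; then iPr3SiOTf, −78 → 0 °C
Reagents that add atoms: 2,2,2-trifluoroethyl formate, O=COCC(F)(F)F; triisopropylsilyl trifluoromethanesulfonate, CC(C)[Si](C(C)C)(C(C)C)OS(=O)(=O)C(F)(F)F
Why: Crossed Claisen formylation of the ester enolate brings in C14, and O-silylation of the lithium chelate (formyl and ester oxygens syn) is expected to give the Z silyl enol ether, with OTIPS cis to the ester carbonyl.

Step 7
Reactants: 8 (2S,3E)-1-(tert-butyldimethylsilyloxy)-4-methylhexa-3,5-dien-2-yl (Z)-2-methyl-3-(triisopropylsilyloxy)prop-2-enoate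
Product: 9 trans-fused cyclohexene γ-lactone, 3-[(tert-butyldimethylsilyloxy)methyl]-4,7a-dimethyl-7-(triisopropylsilyloxy)-3a,6,7,7a-tetrahydroisobenzofuran-1(3H)-one (ring A with C11=C12, CH3-15 β, H-10 α, 14α-OTIPS; lactone carbonyl = C2, lactone oxygen on C9)
Conditions: PhMe (0.01 M), BHT (cat.), 180 °C, sealed tube
Reagents that add atoms: none
Why: Thermal type 1 intramolecular Diels–Alder reaction of an ester-tethered 1,3,8-nonatriene (closest known class: dienyl acrylates giving bicyclic γ-lactones), in which diene C10=C11–C12=C13 and dienophile C1=C14 combine suprafacially in a concerted, asynchronous [4+2] with the peripheral C13–C14 bond more advanced than the tether-internal C1–C10 bond. Two rings close at once: the cyclohexene ring A (six-membered, by the two new σ bonds) and the temporary γ-lactone C10–C9–O–C2–C1 (five-membered, fused mode, through C1–C10). C10 is controlled by allylic 1,3-strain between the C11 methyl and C9, which holds H-9 in the diene plane so that the tether oxygen and CH2OTBS lie on opposite faces and the dienophile reaches only the face carrying the oxygen. C1 is controlled by the three-atom tether, which keeps the ester carbonyl exo with the methyl endo and should give the trans-fused lactone with CH3-15 cis to C9. C14 follows from the Z alkene geometry, which places OTIPS cis to C2 (14α). Regiochemistry is fixed by the tether; the selectivity that is needed and least certain is exo-tether over endo-tether, which the E diene and the Z-OTIPS group (it would sit endo under the diene in the unwanted mode) are expected to secure.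

Step 8
Reactants: 9 trans-fused cyclohexene γ-lactone
Product: 10 hydroxy ketone: ring A (C11=C12, 14α-OTIPS, CH3-15 β) bearing on C1 the 5-methyl-1-oxohex-5-enyl chain (C2 ketone, C3–C5, C16) and on C10 the (1S)-1-hydroxy-2-(tert-butyldimethylsilyloxy)ethyl group (C9, C8)
Conditions: 4-bromo-2-methylbut-1-ene, Li, Et2O, −10 °C; then 9, THF, −78 °C; H2O
Reagents that add atoms: 4-bromo-2-methylbut-1-ene (used as 3-methylbut-3-enyllithium), C=C(C)CCBr
Why: Organolithium addition to a lactone should stop after one addition because the carbonyl has no α-hydrogen, is flanked by quaternary C1 and gives a lithium hemiketalate that is stable at −78 °C; the open hydroxy ketone is expected to predominate over the strained trans-fused lactol.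

Step 9
Reactants: 10 hydroxy ketone
Product: 11 11β,12β-epoxy hydroxy ketone (as 10, with the C11=C12 alkene converted into the β-epoxide)
Conditions: VO(acac)2 (5 mol %), t-BuOOH, CH2Cl2, 0 → 25 °C
Reagents that add atoms: tert-butyl hydroperoxide, CC(C)(C)OO
Why: Hydroxyl-directed vanadium-catalysed epoxidation of a homoallylic alcohol; allylic strain with the C11 methyl places the 9-OH over the β face, so oxygen should be delivered syn to C9, and the chain alkene has no directing hydroxyl at this stage.

Step 10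
Reactants: 11 11β,12β-epoxy hydroxy ketone
Product: 12 (2S)-epoxy diol (as 11, with the C2 ketone reduced to the 2S alcohol)
Conditions: (R)-2-methyl-CBS-oxazaborolidine (0.2 equiv), catecholborane, PhMe, −78 °C
Reagents that add atoms: none
Why: Corey–Bakshi–Shibata reduction differentiates the quaternary C1 (large) from the C3 methylene (small), so the R catalyst should give the 2S carbinol, and catecholborane at −78 °C spares the alkene and the epoxide.

Step 11
Reactants: 12 (2S)-epoxy diol
Product: 13 2,9,11-triol (ring A saturated, 11β-OH, 20α-CH3, 14α-OTIPS, 8-OTBS)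
Conditions: LiEt3BH, THF, 0 → 25 °C
Reagents that add atoms: none
Why: Hydride opening of the trisubstituted epoxide by SN2 attack at the less substituted C12 in the trans-diaxial (Fürst–Plattner) sense should leave the axial tertiary 11β-OH.

Step 12
Reactants: 13 2,9,11-triol
Product: 14 2,9-diacetate (11-OH free)
Conditions: Ac2O, pyridine, DMAP (cat.), CH2Cl2, 0 °C
Reagents that add atoms: acetic anhydride, CC(=O)OC(C)=O
Why: Acylation should take place at the two secondary hydroxyls only, the tertiary 11-OH being too hindered under these conditions.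

Step 13
Reactants: 14 2,9-diacetate
Product: 15 primary C8 alcohol (TBS removed, TIPS kept)
Conditions: HF·pyridine, pyridine, THF, 0 °C
Reagents that add atoms: none
Why: Buffered fluoride cleaves the primary TBS ether much faster than the hindered secondary TIPS ether, and the acidic medium suppresses 9→8 acetyl migration.

Step 14
Reactants: 15 primary C8 alcohol
Product: 16 C8 aldehyde (α-acetoxy aldehyde)
Conditions: Dess–Martin periodinane, CH2Cl2, 0 °C
Reagents that add atoms: none
Why: Dess–Martin oxidation gives the aldehyde under non-basic conditions that should leave the α-acetoxy centre C9 and the tertiary alcohol untouched.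

Step 15
Reactants: 16 C8 aldehyde
Product: 17 syn 8-hydroxy-7-(methoxymethoxy) adduct carrying the C6 vinyl group on C7 (7S)
Conditions: CH2=CHCH2OCH2OCH3, s-BuLi, THF, −78 °C; (+)-Ipc2BOMe (from (−)-α-pinene); BF3·OEt2; then 16, −78 °C; H2O2, pH 7 buffer
Reagents that add atoms: allyl methoxymethyl ether (used as its (Z)-γ-boryl derivative), C=CCOCOC
Why: Brown alkoxyallylboration through a chair Zimmerman–Traxler transition state: the Z reagent should give the syn adduct and the isopinocampheyl groups should set C7 under reagent control, while the C8 configuration is irrelevant because C8 is oxidised next.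

Step 16
Reactants: 17 syn 8-hydroxy-7-(methoxymethoxy) adduct
Product: 18 C8 ketone (9-OAc, 7-OMOM)
Conditions: Dess–Martin periodinane, CH2Cl2, 0 → 25 °C
Reagents that add atoms: none
Why: Dess–Martin oxidation of the only secondary alcohol should give the ketone without epimerising the flanking C7 and C9 centres.

Step 17
Reactants: 18 C8 ketone
Product: 19 7-hydroxy C8 ketone
Conditions: Me2BBr, CH2Cl2, −78 °C; then H2O/THF
Reagents that add atoms: none
Why: Bromodimethylborane cleaves the methoxymethyl acetal at low temperature and should spare the acetates, the silyl ether and the allylic α-ketol.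

Step 18
Reactants: 19 7-hydroxy C8 ketone
Product: 20 7-O-(2-bromopropanoyl) C8 ketone
Conditions: CH3CHBrCOBr, pyridine, CH2Cl2, −40 °C
Reagents that add atoms: 2-bromopropanoyl bromide, CC(Br)C(Br)=O
Why: Acylation of the only secondary hydroxyl places C19, C17 and C18 on O-7, ready for ring closure.

Step 19
Reactants: 20 7-O-(2-bromopropanoyl) C8 ketone
Product: 21 β-hydroxy-γ-lactone (ring C closed; 8-OH and CH3-18 cis, C9 trans to C6; vinyl on C7 and 3-methylbut-3-enyl chain on C2 still open)
Conditions: SmI2 (2.2 equiv), THF, −78 °C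
Reagents that add atoms: none
Why: Intramolecular Reformatsky reaction: the C–Br bond is reduced first and the chelated samarium enolate adds to the C8 ketone in a five-membered ring closure in which the large C9 substituent should sit trans to the C7 vinyl group and the C17 methyl trans to C9, giving 8S and 17R.

Step 20
Reactants: 21 β-hydroxy-γ-lactone
Product: 22 14-O-triisopropylsilyl derivative of the target
Conditions: second-generation Hoveyda–Grubbs catalyst (10 mol %), PhMe (1 mM), 80 °C
Reagents that add atoms: none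
Why: Ring-closing metathesis between the 1,1-disubstituted C5 alkene and the C6 vinyl group should close ring B, and the ten-membered ring allows only the Z trisubstituted alkene.

Step 21
Reactants: 22 14-O-triisopropylsilyl derivative of the target
Product: 23 target
Conditions: HF·pyridine, MeCN, 0 → 25 °C
Reagents that add atoms: none
Why: Fluoride-mediated cleavage of the last silyl ether under acidic conditions should leave the acetates, the lactone and the tertiary alcohols intact and avoid 2→14 acetyl migration.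

**Compound list**
1 | (R)-2,2-dimethyl-1,3-dioxolane-4-carbaldehyde | O=C[C@H]1COC(C)(C)O1 | starting material
2 | (E)-3-[(4S)-2,2-dimethyl-1,3-dioxolan-4-yl]-2-methylprop-2-enal | O=C/C(C)=C/[C@H]1COC(C)(C)O1 | intermediate
3 | (4S)-2,2-dimethyl-4-[(1E)-2-methylbuta-1,3-dienyl]-1,3-dioxolane | C=C/C(C)=C/[C@H]1COC(C)(C)O1 | intermediate
4 | (2S,3E)-4-methylhexa-3,5-diene-1,2-diol | C=C/C(C)=C/[C@@H](CO)O | intermediate
5 | (2S,3E)-1-(tert-butyldimethylsilyloxy)-4-methylhexa-3,5-dien-2-ol | C=C/C(C)=C/[C@@H](CO[Si](C)(C)C(C)(C)C)O | intermediate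
6 | (2S,3E)-1-(tert-butyldimethylsilyloxy)-4-methylhexa-3,5-dien-2-yl propanoate | C=C/C(C)=C/[C@@H](CO[Si](C)(C)C(C)(C)C)OC(=O)CC | intermediate
7 | lithium (Z)-enolate of the 2-formylpropanoate ester of 5 | C=C/C(C)=C/[C@@H](CO[Si](C)(C)C(C)(C)C)OC(=O)/C(C)=C\[O-].[Li+] | intermediate
8 | (2S,3E)-1-(tert-butyldimethylsilyloxy)-4-methylhexa-3,5-dien-2-yl (Z)-2-methyl-3-(triisopropylsilyloxy)prop-2-enoate | C=C/C(C)=C/[C@@H](CO[Si](C)(C)C(C)(C)C)OC(=O)/C(C)=C\O[Si](C(C)C)(C(C)C)C(C)C | intermediate
9 | trans-fused cyclohexene γ-lactone (ring A, C11=C12, 14α-OTIPS, lactone C=O = C2) | CC(C)(C)[Si](C)(C)OC[C@H]1OC(=O)[C@@]2(C)[C@@H](O[Si](C(C)C)(C(C)C)C(C)C)CC=C(C)[C@H]12 | intermediate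
10 | hydroxy ketone (C2 ketone with C3–C5 chain, 9-OH) | CC(C)(C)[Si](C)(C)OC[C@@H](O)[C@@H]1[C@](C(=O)CCC(C)=C)(C)[C@@H](O[Si](C(C)C)(C(C)C)C(C)C)CC=C1C | intermediate
11 | 11β,12β-epoxy hydroxy ketone | CC(C)(C)[Si](C)(C)OC[C@@H](O)[C@@H]1[C@](C(=O)CCC(C)=C)(C)[C@@H](O[Si](C(C)C)(C(C)C)C(C)C)C[C@@H]2O[C@]12C | intermediate
12 | (2S)-epoxy diol | CC(C)(C)[Si](C)(C)OC[C@@H](O)[C@@H]1[C@]([C@@H](O)CCC(C)=C)(C)[C@@H](O[Si](C(C)C)(C(C)C)C(C)C)C[C@@H]2O[C@]12C | intermediate
13 | 2,9,11-triol | CC(C)(C)[Si](C)(C)OC[C@@H](O)[C@@H]1[C@]([C@@H](O)CCC(C)=C)(C)[C@@H](O[Si](C(C)C)(C(C)C)C(C)C)CC[C@]1(C)O | intermediate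
14 | 2,9-diacetate | CC(C)(C)[Si](C)(C)OC[C@@H](OC(C)=O)[C@@H]1[C@]([C@@H](OC(C)=O)CCC(C)=C)(C)[C@@H](O[Si](C(C)C)(C(C)C)C(C)C)CC[C@]1(C)O | intermediate
15 | primary C8 alcohol | OC[C@@H](OC(C)=O)[C@@H]1[C@]([C@@H](OC(C)=O)CCC(C)=C)(C)[C@@H](O[Si](C(C)C)(C(C)C)C(C)C)CC[C@]1(C)O | intermediate
16 | C8 aldehyde | O=C[C@@H](OC(C)=O)[C@@H]1[C@]([C@@H](OC(C)=O)CCC(C)=C)(C)[C@@H](O[Si](C(C)C)(C(C)C)C(C)C)CC[C@]1(C)O | intermediate
17 | syn 8-hydroxy-7-(methoxymethoxy) adduct | C=C[C@H](OCOC)[C@@H](O)[C@@H](OC(C)=O)[C@@H]1[C@]([C@@H](OC(C)=O)CCC(C)=C)(C)[C@@H](O[Si](C(C)C)(C(C)C)C(C)C)CC[C@]1(C)O | intermediate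
18 | C8 ketone (7-OMOM) | C=C[C@H](OCOC)C(=O)[C@@H](OC(C)=O)[C@@H]1[C@]([C@@H](OC(C)=O)CCC(C)=C)(C)[C@@H](O[Si](C(C)C)(C(C)C)C(C)C)CC[C@]1(C)O | intermediate
19 | 7-hydroxy C8 ketone | C=C[C@H](O)C(=O)[C@@H](OC(C)=O)[C@@H]1[C@]([C@@H](OC(C)=O)CCC(C)=C)(C)[C@@H](O[Si](C(C)C)(C(C)C)C(C)C)CC[C@]1(C)O | intermediate
20 | 7-O-(2-bromopropanoyl) C8 ketone | C=C[C@H](OC(=O)C(C)Br)C(=O)[C@@H](OC(C)=O)[C@@H]1[C@]([C@@H](OC(C)=O)CCC(C)=C)(C)[C@@H](O[Si](C(C)C)(C(C)C)C(C)C)CC[C@]1(C)O | intermediate
21 | β-hydroxy-γ-lactone, ring B still open | C=C[C@@H]1OC(=O)[C@H](C)[C@@]1(O)[C@@H](OC(C)=O)[C@@H]2[C@]([C@@H](OC(C)=O)CCC(C)=C)(C)[C@@H](O[Si](C(C)C)(C(C)C)C(C)C)CC[C@]2(C)O | intermediate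
22 | 14-O-triisopropylsilyl derivative of the target | CC(=O)O[C@H]1CC/C(C)=C\[C@@H]2OC(=O)[C@H](C)[C@@]2(O)[C@@H](OC(C)=O)[C@@H]2[C@]1(C)[C@@H](O[Si](C(C)C)(C(C)C)C(C)C)CC[C@]2(C)O | intermediate
23 | target | CC(=O)O[C@H]1CC/C(C)=C\[C@@H]2OC(=O)[C@H](C)[C@@]2(O)[C@@H](OC(C)=O)[C@@H]2[C@]1(C)[C@@H](O)CC[C@]2(C)O | target

**Totals:** 21 steps; longest linear sequence 21 steps (1 → 23).

**Steps most likely to fail**

Step 7. The donor-substituted dienophile may react too slowly at temperatures the dienyl ester tolerates, or the endo-tether mode may compete and erode the trans ring fusion. The fallback sets out from 5 and returns at 9. Alcohol 5 is esterified (DCC, DMAP) with (E)-2-methyl-3-(pinacolboryl)prop-2-enoic acid to give the dienyl boryl-acrylate F1, whose boron-substituted, non-donor dienophile should undergo the same tethered cycloaddition at lower temperature to the 14β-boryl lactone F2. Oxidation of the C–B bond with retention (NaBO3·4H2O) gives the 14β-hydroxy lactone F3, and Dess–Martin oxidation gives the 14-oxo lactone F4. Reduction with LiBH(s-Bu)3 from the equatorial side then gives the 14α-hydroxy lactone F5, so that C14 is set by the hydride and not by alkene geometry. Silylation (iPr3SiOTf, 2,6-lutidine) returns 9.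

Step 20. Oligomerisation may outrun ring closure, because the trans-fused lactone and the allylic lactone oxygen disfavour the metallacycle that leads to the trisubstituted ring alkene. The fallback sets out from 17 and returns at 22: the carbocycle is closed before the lactone exists. Metathesis of the more flexible 17 gives the cyclodecene hydroxy ether F6. Dess–Martin oxidation gives the ring-B ketone F7, Me2BBr gives the ring-B α-ketol F8, and 2-bromopropanoyl bromide gives the ring-B bromopropanoate F9. The SmI2 Reformatsky closure, now transannularly constrained, gives 22.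

Step 19. Electron transfer to the doubly α-oxygenated ketone (loss of an acyloxy group) may compete with C–Br reduction, or the cyclic aldol may show poor facial control. The fallback sets out from 18 and returns at 21. An intermolecular zinc Reformatsky addition of ethyl 2-bromopropanoate to 18, under chelation control by the 7-OMOM group, should give the β-hydroxy ester F10. Me2BBr then removes the methoxymethyl group and the freed 7-OH lactonises onto the ethyl ester to give 21.

**Further compounds**
F1 | step 7 | dienyl (E)-2-methyl-3-(pinacolboryl)prop-2-enoate of 5 | C=C/C(C)=C/[C@@H](CO[Si](C)(C)C(C)(C)C)OC(=O)/C(C)=C/B1OC(C)(C)C(C)(C)O1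
F2 | step 7 | 14β-(pinacolboryl) trans-fused cyclohexene γ-lactone | CC(C)(C)[Si](C)(C)OC[C@H]1OC(=O)[C@@]2(C)[C@H](B3OC(C)(C)C(C)(C)O3)CC=C(C)[C@H]12
F3 | step 7 | 14β-hydroxy lactone | CC(C)(C)[Si](C)(C)OC[C@H]1OC(=O)[C@@]2(C)[C@H](O)CC=C(C)[C@H]12
F4 | step 7 | 14-oxo lactone | CC(C)(C)[Si](C)(C)OC[C@H]1OC(=O)[C@@]2(C)C(=O)CC=C(C)[C@H]12
F5 | step 7 | 14α-hydroxy lactone | CC(C)(C)[Si](C)(C)OC[C@H]1OC(=O)[C@@]2(C)[C@@H](O)CC=C(C)[C@H]12
F6 | step 20 | cyclodecene with 8-OH and 7-OMOM (ring B closed, no lactone) | CC(=O)O[C@H]1CC/C(C)=C\[C@H](OCOC)[C@@H](O)[C@@H](OC(C)=O)[C@@H]2[C@]1(C)[C@@H](O[Si](C(C)C)(C(C)C)C(C)C)CC[C@]2(C)O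
F7 | step 20 | ring-B C8 ketone (7-OMOM) | CC(=O)O[C@H]1CC/C(C)=C\[C@H](OCOC)C(=O)[C@@H](OC(C)=O)[C@@H]2[C@]1(C)[C@@H](O[Si](C(C)C)(C(C)C)C(C)C)CC[C@]2(C)O
F8 | step 20 | ring-B 7-hydroxy C8 ketone | CC(=O)O[C@H]1CC/C(C)=C\[C@H](O)C(=O)[C@@H](OC(C)=O)[C@@H]2[C@]1(C)[C@@H](O[Si](C(C)C)(C(C)C)C(C)C)CC[C@]2(C)O
F9 | step 20 | ring-B 7-O-(2-bromopropanoyl) C8 ketone | CC(=O)O[C@H]1CC/C(C)=C\[C@H](OC(=O)C(C)Br)C(=O)[C@@H](OC(C)=O)[C@@H]2[C@]1(C)[C@@H](O[Si](C(C)C)(C(C)C)C(C)C)CC[C@]2(C)O
F10 | step 19 | open-chain β-hydroxy ethyl ester (8-OH, 7-OMOM) | C=C[C@H](OCOC)[C@@](O)([C@@H](C)C(=O)OCC)[C@@H](OC(C)=O)[C@@H]1[C@]([C@@H](OC(C)=O)CCC(C)=C)(C)[C@@H](O[Si](C(C)C)(C(C)C)C(C)C)CC[C@]1(C)O
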